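**Plan**

- Retrosynthesis: the four phenolic C–O bonds (C4–O and C5–O of ring A and of ring B) are first traded for C–B bonds. The ring bonds C3–C4 and C5–C6 of both benzene rings are cut next, and the benzylic C–O ether bond and the C–Br bonds last.
- Enabling feature: in each ring (C1 benzylic, C2/C3/C6 brominated, C4/C5 hydroxylated) the neighbouring carbons C4–C5 form a symmetric two-carbon unit that an alkyne bearing two boron atoms can supply. The chain C6–C1–C2–C3, with its CH2O arm and three bromines, is the carbon frame of a 2,4,5-tribromo-3-thenyl ring whose sulfur can leave as SO2.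
- Forward: 3-methylthiophene is perbrominated, its methyl group is functionalised, and two thenyl halves are joined through the ether oxygen before any benzene ring exists. Both sulfurs are then oxidised to sulfones.
- Ring A and ring B arise in one operation by a double [4+2] cycloaddition/SO2 extrusion with the diborylalkyne. Oxidation of the four C–B bonds releases the two catechols in the last step.
- Stereochemistry: the target has no stereocentre, so nothing has to be set. The bridgehead centres of the transient cycloadducts vanish when SO2 is lost.

Key step: step 6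

Remark: the bridged sulfone cycloadducts are assumed to lose SO2 faster than they form, as is usual for alkyne adducts of thiophene 1,1-dioxides, so they are treated as non-isolated racemic intermediates.

**Route**

Step 1
Reactants: 1 3-methylthiophene; 2 bromine (three equivalents are consumed)
Product: 3 2,4,5-tribromo-3-methylthiophene
Conditions: Br2 (3.5 equiv), CHCl3/AcOH (1:1), 0 °C then 60 °C, dark
Reagents that add atoms: bromine, BrBr (compound 2; each of the three molecules consumed leaves one bromine atom on the ring)
Why: Three successive electrophilic aromatic brominations, each using one molecule of Br2 and releasing one HBr, take the two alpha positions first and, with the excess of Br2 and warming, the remaining beta position C4, while the methyl group is untouched under ionic conditions in the dark.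

Step 2
Reactants: 3 2,4,5-tribromo-3-methylthiophene
Product: 4 2,4,5-tribromo-3-(bromomethyl)thiophene
Conditions: NBS (1.05 equiv), AIBN (5 mol %), PhCF3, 90 °C
Reagents that add atoms: N-bromosuccinimide, O=C1CCC(=O)N1Br
Why: Wohl–Ziegler radical bromination can only strike the thenylic methyl C–H bonds because every ring position is blocked, and one equivalent of NBS together with the two flanking bromines should hold the reaction at the monobromide.

Step 3
Reactants: 4 2,4,5-tribromo-3-(bromomethyl)thiophene (about half of the material)
Product: 5 (2,4,5-tribromothiophen-3-yl)methanol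
Conditions: CaCO3 (3 equiv), 1,4-dioxane/H2O (1:1), reflux
Reagents that add atoms: water, O
Why: Solvolytic hydrolysis (nucleophilic substitution) of the primary thenylic bromide by water should give the alcohol, with CaCO3 taking up the HBr so that no acid-promoted side reaction of the product intervenes.

Step 4
Reactants: 5 (2,4,5-tribromothiophen-3-yl)methanol; 4 2,4,5-tribromo-3-(bromomethyl)thiophene
Product: 6 bis[(2,4,5-tribromothiophen-3-yl)methyl] ether
Conditions: NaH (1.2 equiv), THF, 0 °C; then 4 (1.0 equiv), Bu4NI (10 mol %), 0 °C to 40 °C
Reagents that add atoms: none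
Why: Williamson ether synthesis, in which the sodium alkoxide of 5 displaces bromide from the primary thenylic carbon of 4 in an SN2 reaction, the perbrominated rings offering no acidic C–H bond and no site that alkoxide attacks at this temperature.

Step 5
Reactants: 6 bis[(2,4,5-tribromothiophen-3-yl)methyl] ether
Product: 7 bis[(2,4,5-tribromo-1,1-dioxothiophen-3-yl)methyl] ether
Conditions: urea·H2O2 (10 equiv), (CF3CO)2O (10 equiv), MeCN/CH2Cl2, 0 °C to rt
Reagents that add atoms: trifluoroperacetic acid, OOC(=O)C(F)(F)F (made in the flask from urea–hydrogen peroxide, NC(N)=O.OO, and trifluoroacetic anhydride, O=C(OC(=O)C(F)(F)F)C(F)(F)F)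
Why: Electrophilic oxygen transfer from CF3CO3H, the established way of turning tetrahalothiophenes into their 1,1-dioxides, should oxidise each sulfur twice (the sulfoxide reacting faster than the thiophene), while the ether and the C–Br bonds are inert to peracid and the fully substituted dioxide rings cannot dimerise.

Step 6
Reactants: 7 bis[(2,4,5-tribromo-1,1-dioxothiophen-3-yl)methyl] ether; 8 1,2-bis(4,4,5,5-tetramethyl-1,3,2-dioxaborolan-2-yl)ethyne
Product: 12 bis[2,3,6-tribromo-4,5-bis(4,4,5,5-tetramethyl-1,3,2-dioxaborolan-2-yl)benzyl] ether, via bridged monoadduct 9 (not isolated), via half-annulated sulfone 10 (not isolated), via bridged second adduct 11 (not isolated)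
Conditions: 8 (6 equiv), 1,2-dichlorobenzene, 140 °C, slow argon sweep
Reagents that add atoms: none
Why: Proposed new method: each tribromothiophene 1,1-dioxide ring of 7 is a non-aromatic, electron-poor diene held s-cis by the ring, and alkyne 8 should add across its C2 and C5 in an inverse-electron-demand [4+2] cycloaddition to a 7-thiabicyclo[2.2.1]hepta-2,5-diene 7,7-dioxide, which expels SO2 in a thermally allowed cheletropic step and is thereby aromatised irreversibly. The closest known reaction types are the Diels–Alder/SO2-extrusion benzannulation of tetrahalothiophene 1,1-dioxides with alkynes and alkenes and the cycloaddition/extrusion benzannulation of alkynyl pinacol boronates with 2-pyrones, cyclopentadienones and 1,2,4,5-tetrazines; the pairing of a halothiophene dioxide with a boryl alkyne is what is new. Ring A and ring B are each closed by an intermolecular [4+2] cycloaddition that forms the C3–C4 and C5–C6 bonds, the first ring by way of 9 and 10 and the second by way of 11. No stereocentre is present in 12, and the bridgehead centres of 9 and 11 disappear together with SO2. Regiochemistry does not arise because 8 is symmetric, so the only selectivity needed is cycloaddition ahead of thermal decay of the dioxide and of C–B protonolysis; the fully substituted diene (no self-dimerisation), the excess of 8, the dry aprotic medium and the removal of SO2 in the gas stream are meant to secure it.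

Step 7
Reactants: 12 bis[2,3,6-tribromo-4,5-bis(4,4,5,5-tetramethyl-1,3,2-dioxaborolan-2-yl)benzyl] ether
Product: 13 bis(2,3,6-tribromo-4,5-dihydroxybenzyl) ether
Conditions: NaBO3·4H2O (6 equiv), THF/H2O (1:1), 0 °C to rt, argon; then aq. Na2S2O4/NaH2PO4 work-up (pH 5–6)
Reagents that add atoms: sodium perborate tetrahydrate, [Na+].[O-]OB=O.O.O.O.O
Why: Oxidation of aryl boronic esters to phenols, in which hydroperoxide from NaBO3 adds to each boron, the aryl group migrates from boron to oxygen at the carbon that carried boron, and hydrolysis of the borate should release both catechols under mild, acid-free conditions that leave the para-hydroxybenzylic ether and the C–Br bonds intact.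

**Compound list**

1 | 3-methylthiophene | Cc1ccsc1 | starting material
2 | bromine | BrBr | starting material
3 | 2,4,5-tribromo-3-methylthiophene | Cc1c(Br)sc(Br)c1Br | intermediate
4 | 2,4,5-tribromo-3-(bromomethyl)thiophene | BrCc1c(Br)sc(Br)c1Br | intermediate
5 | (2,4,5-tribromothiophen-3-yl)methanol | OCc1c(Br)sc(Br)c1Br | intermediate
6 | bis[(2,4,5-tribromothiophen-3-yl)methyl] ether | Brc1sc(Br)c(COCc2c(Br)sc(Br)c2Br)c1Br | intermediate
7 | bis[(2,4,5-tribromo-1,1-dioxothiophen-3-yl)methyl] ether | O=S1(=O)C(Br)=C(Br)C(COCC2=C(Br)S(=O)(=O)C(Br)=C2Br)=C1Br | intermediate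
8 | 1,2-bis(4,4,5,5-tetramethyl-1,3,2-dioxaborolan-2-yl)ethyne | CC1(C)OB(OC1(C)C)C#CB1OC(C)(C)C(C)(C)O1 | starting material
9 | 1,2,4-tribromo-5,6-bis(4,4,5,5-tetramethyl-1,3,2-dioxaborolan-2-yl)-3-{[(2,4,5-tribromo-1,1-dioxothiophen-3-yl)methoxy]methyl}-7-thiabicyclo[2.2.1]hepta-2,5-diene 7,7-dioxide (racemic, bridgeheads tied by the bicycle) | O=S1(=O)C2(Br)C(COCC3=C(Br)S(=O)(=O)C(Br)=C3Br)=C(Br)C1(Br)C(B3OC(C)(C)C(C)(C)O3)=C2B4OC(C)(C)C(C)(C)O4 | intermediate (not isolated)
10 | 2,4,5-tribromo-3-{[2,3,6-tribromo-4,5-bis(4,4,5,5-tetramethyl-1,3,2-dioxaborolan-2-yl)benzyloxy]methyl}thiophene 1,1-dioxide | CC1(C)OB(OC1(C)C)c1c(Br)c(Br)c(COCC2=C(Br)S(=O)(=O)C(Br)=C2Br)c(Br)c1B1OC(C)(C)C(C)(C)O1 | intermediate (not isolated)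
11 | 1,2,4-tribromo-5,6-bis(4,4,5,5-tetramethyl-1,3,2-dioxaborolan-2-yl)-3-{[2,3,6-tribromo-4,5-bis(4,4,5,5-tetramethyl-1,3,2-dioxaborolan-2-yl)benzyloxy]methyl}-7-thiabicyclo[2.2.1]hepta-2,5-diene 7,7-dioxide (racemic, bridgeheads tied by the bicycle) | CC1(C)OB(OC1(C)C)c1c(Br)c(Br)c(COCC2=C(Br)C3(Br)C(B4OC(C)(C)C(C)(C)O4)=C(B4OC(C)(C)C(C)(C)O4)C2(Br)S3(=O)=O)c(Br)c1B1OC(C)(C)C(C)(C)O1 | intermediate (not isolated)
12 | bis[2,3,6-tribromo-4,5-bis(4,4,5,5-tetramethyl-1,3,2-dioxaborolan-2-yl)benzyl] ether | CC1(C)OB(OC1(C)C)c1c(Br)c(Br)c(COCc2c(Br)c(Br)c(B3OC(C)(C)C(C)(C)O3)c(B3OC(C)(C)C(C)(C)O3)c2Br)c(Br)c1B1OC(C)(C)C(C)(C)O1 | intermediate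
13 | bis(2,3,6-tribromo-4,5-dihydroxybenzyl) ether (achiral) | Oc1c(O)c(Br)c(COCc2c(Br)c(O)c(O)c(Br)c2Br)c(Br)c1Br | target

**Count**

Total steps: 7. Longest linear sequence: 7 steps (1 → 3 → 4 → 5 → 6 → 7 → 12 → 13; compound 4 is used in both step 3 and step 4).

**Steps most likely to fail**

1. Step 6. The [4+2] addition of the hindered, only weakly nucleophilic diborylalkyne may be slower than thermal decay of the bis(diene). It may also stall after ring A, so that material collects at the half-annulated stage, and traces of protic species may strip boron from the product. The fallback uses known chemistry and brings the oxygen atoms in directly with an alkene dienophile at the dihydro oxidation level. It sets out from 7, which is heated with excess vinylene carbonate (1,3-dioxol-2-one) in chlorobenzene at 110–130 °C. Halothiophene dioxides add to alkenes far more readily than to alkynes and the adducts shed SO2 as they form, so this should give bis[(4,6,7-tribromo-2-oxo-3a,7a-dihydro-1,3-benzodioxol-5-yl)methyl] ether F1 (cis ring fusions, mixture of diastereomers). Dehydrogenation with DDQ in refluxing chlorobenzene should aromatise both rings to bis[(4,6,7-tribromo-2-oxo-1,3-benzodioxol-5-yl)methyl] ether F2. The two cyclic aryl carbonates are then hydrolysed with aqueous NaHCO3 in THF at room temperature under argon. This comes back to the route at the target 13 and bypasses 12 and step 7.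

2. Step 7. Base-induced protodeboronation of the crowded ortho-bromo aryl boronates may compete with oxygen insertion. The freed electron-poor catechols may also be oxidised further to ortho-quinones or ionise the para-hydroxybenzylic ether during the aqueous oxidation and work-up. The fallback separates oxygen insertion from the handling of the free bis-catechol. It sets out from 12, which is treated with anhydrous trimethylamine N-oxide in THF at room temperature; oxygen is delivered to each C–B bond without hydroxide or peroxide present. The resulting aryl borates are acetylated in the same flask (Ac2O, pyridine, DMAP) to bis(4,5-diacetoxy-2,3,6-tribromobenzyl) ether F3, which can be purified on silica. Methanolysis with catalytic K2CO3 in MeOH at 0 °C under argon, followed by NaH2PO4 quench, comes back to the route at 13.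

3. Step 5. The second sulfur may resist oxidation once the molecule has become strongly electron-poor, or the bis(diene) may be degraded by the long exposure to the acidic peracid medium. The fallback oxidises before the halves are joined and forms the ether without alkoxide. It sets out from 4, which has one sulfur per molecule and is the closest analogue of tetrabromothiophene. CF3CO3H converts it into 2,4,5-tribromo-3-(bromomethyl)thiophene 1,1-dioxide F4. Part of F4 is hydrolysed with Ag2CO3 in aqueous acetone at room temperature to (2,4,5-tribromo-1,1-dioxothiophen-3-yl)methanol F5. F5 and F4 are then joined by Ag2O-mediated etherification (CH2Cl2, 4 Å molecular sieves, rt), conditions that the electrophilic dioxide should tolerate, and the sequence comes back to the route at 7.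

**Further compounds**

F1 | step 6 | bis[(4,6,7-tribromo-2-oxo-3a,7a-dihydro-1,3-benzodioxol-5-yl)methyl] ether (cis-fused, mixture of diastereomers) | O=C1OC2C(Br)=C(Br)C(COCC3=C(Br)C4OC(=O)OC4C(Br)=C3Br)=C(Br)C2O1
F2 | step 6 | bis[(4,6,7-tribromo-2-oxo-1,3-benzodioxol-5-yl)methyl] ether | O=C1Oc2c(Br)c(Br)c(COCc3c(Br)c(Br)c4OC(=O)Oc4c3Br)c(Br)c2O1
F3 | step 7 | bis(4,5-diacetoxy-2,3,6-tribromobenzyl) ether | CC(=O)Oc1c(OC(C)=O)c(Br)c(COCc2c(Br)c(OC(C)=O)c(OC(C)=O)c(Br)c2Br)c(Br)c1Br
F4 | step 5 | 2,4,5-tribromo-3-(bromomethyl)thiophene 1,1-dioxide | O=S1(=O)C(Br)=C(Br)C(CBr)=C1Br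
F5 | step 5 | (2,4,5-tribromo-1,1-dioxothiophen-3-yl)methanol | O=S1(=O)C(Br)=C(Br)C(CO)=C1Br
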